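(All runs were computed from invented constants; noise was put on by code.)

We cannot balance the charge from these runs, because target is the one species they read; what we can do is turn the early readings into a time.

| flask | starting material | remark | time |
|---|---|---|---|
| red | 0.034 M | run made earlier |  |
| green | 0.075 M | run made earlier |  |
| flask | 0.050 M |  | 5.0 min |

- red (time / min: target / %): 0.417: 6; 1.00: 16; 2.00: 22; 3.00: 27
- green (time / min: target / %): 0.417: 6; 1.00: 11; 2.00: 23; 3.00: 22

(each reading ± 2 percentage points)



- amount of target in percent of the starting material charged, at 15 s, 80 s and 5.0 min

The red and green runs differ by at most 5 percentage points against a scatter of 2 points, so we use their means for the flask, whose charge lies between theirs. Their readings at 1.00 min give an early pace, roughly the initial rate, that would turn the whole charge into target in 7.41 min; we call this the filling time.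

In the first instants, time divided by the filling time gives the amount of target. At 0.417 min that line says 5.63%, and the runs read 6% and 6%, so we take 3.38% at 15 s.

In the middle the line starts to fail. At 3.00 min it says 40.5%, while the mean reading is 24.5%. Something is slowing the gain of target, and target alone cannot show what. We therefore read 80 s between the means and get 16.5%.

For the end, the mean reading at 2.00 min is 22.5%, so the mean gained 2 points over the last minute read, and carrying that gain forward gives 28.5% at 5.0 min.

The forecast gave 4%, 16.5% and 28%, and it held its last value uncertain, since “the plateau is poorly defined and the target could decline”. Our figure is lower at 15 s and higher at 5.0 min.

The flask gives 4.09%, 16.8% and 29.9%.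

    starting material ⇌ target + by-product (K = 0.0730 M, k = 0.00290 s⁻¹)
    starting material + target → side product (k = 0.110 L mol⁻¹ s⁻¹)

At 5.0 min the filling-time line stands at 67.5%, whereas this flask holds 29.9% of target, beside 32.6% starting material and 37.6% side product, each side product counted as two. Target in this flask is still made faster than it is used up at 5.00 min, but with each step taken net the ratio has shrunk from 2.60 at 1.67 min to 1.23, and by 50.0 min the flask holds 10.1% target.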